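## The problem

The target is a 3,4-dihydronaphthalen-1(2H)-one. Ring A comprises C1–C4, C4a and C8a; ring B is the benzene ring C4a–C8a. Ring B carries five substituents: the two fusion carbons, a 4-hydroxy-2-pyranon-6-yl group at C5, a 3-methylbutyl group at C6 and a hydroxyl at C8, so that only C7 bears hydrogen. The single stereocentre, C3 (R), is a carbinol β to the C1 ketone; no other centre can relay or correct it, so it must come from a reagent-controlled step and be carried as an ether. This β-hydroxy ketone is the fragile part: acid or base dehydrates it and aromatises ring A to a naphthalenediol, and retro-aldol opening would racemise C3, so the C3 oxygen is best freed last under near-neutral conditions. The 4-hydroxy-2-pyranone is an acidic vinylogous acid on a di-ortho-substituted carbon (between the C6 chain and C4); its bond to C5 is not a stable stereogenic axis, and it is best built late from a small, linear precursor. Ring A closures onto a preformed arene (Friedel–Crafts type) would be steered para to the oxygen and give the wrong fusion pattern, so the placement of five substituents on ring B is the central issue. The enabling feature is the C8 hydroxyl next to fusion carbon C8a, with C7–H beside it and an alkyl group at C6: this is the pattern left when a 2,4-disubstituted furan (C4a, C5, C6, C7 and its oxygen) merges with a tethered alkyne (C8a, C8) under gold catalysis, the C4–C1 chain becoming ring A. A thermal furan Diels–Alder reaction on the same tether would leave the oxygen on C7; only the gold pathway can move it to C8, and with this substitution pattern that move has to be enforced.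

## Retrosynthesis

**28 ⇒ 27.** Only the C3 O–Si bond is cut. Keeping C3 as its tert-butyldimethylsilyl ether until the end protects the β-hydroxy ketone from every earlier reagent. The forward step must desilylate without base or strong acid.

**27 ⇒ 26.** The pyranone O1′–C6′ bond is cut, giving the aryl ynone β-keto tert-butyl ester 26. The neighbouring options are a Claisen-type assembly through an aroyl derivative at C5, or cross-coupling of a preformed pyranone; both require bond formation at a carbon flanked by two ortho substituents. An alkyne places only a linear sp carbon there. The forward reaction needs 6-endo attack of the ester oxygen on the activated alkyne while the C3 oxygen is still silylated, so that it cannot add to the ynone.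

**26 ⇒ 25 ⇒ 24.** The C1 ketone and the ynone carbonyl are traced back to carbinols, and the C1 carbinol to its triethylsilyl ether. One oxidant selective for benzylic and propargylic alcohols creates both carbonyls in a single step and merges all epimers into one compound.

**24 ⇒ 18 + 23.** The C5–C(sp) bond is cut (Sonogashira coupling). Alkyne 23 comes from tert-butyl acetate 19 and silyl ynal 20 through aldol adduct 22. The coupling must tolerate a free phenol and two ortho alkyl groups on iodide 18.

**18 ⇒ 17.** The C5–iodine bond is cut. In phenol 17 the position para to the hydroxyl is C5, and one ortho position is the fusion carbon, so electrophilic iodination has only C7 as a competitor.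

**17 ⇒ 15 (through 16).** Both C4a–C8a and C7–C8 are cut and the phenol oxygen is returned to a furan. This removes both rings and leaves an open-chain furan-yne with one stereocentre. Against a thermal furan Diels–Alder reaction, the gold pathway transfers the oxygen to the alkyne-derived carbon C8. With hydrogen on C8, however, the intermediate C7–C8 arene oxide is expected to open toward the cation stabilised by the C6 and C4a alkyl groups, which would leave the oxygen on C7. The alkyne is therefore capped with a trimethylsilyl group: a silicon on C8 should direct the opening the other way and then be lost. C1 is kept sp3 as a silyl ether, because a conjugated ynone would invert the polarisation of the alkyne.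

**15 ⇒ 14 ⇒ 13.** The C1–C8a bond is cut (acetylide addition to aldehyde 13) and the C1 O–Si bond removed. The C1 configuration is irrelevant, so no control is required.

**13 ⇒ 11 ⇒ 10 ⇒ 8.** The aldehyde is traced to a terminal alkene, and the C2–C3 bond is cut as an asymmetric allylation of aldehyde 8. This is the only stereo-defining step; reagent control is preferred because no neighbouring centre exists.

**8 ⇒ 7 ⇒ 5 ⇒ 4 ⇒ 1 + 2.** Aldehyde 8 is reached from alcohol 7, and this from vinylfuran 5 and aldehyde 4 (one-carbon homologation). The C6–alkyl bond is cut as a Negishi coupling of commercial bromofuraldehyde 1 with the zinc reagent from bromide 2. The labile furylacetaldehyde 8 is generated only immediately before use.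

## Roads not taken

**Alternative 1:** The C2–C3 bond is cut. In the forward direction a dinuclear zinc catalyst (from ZnEt2 and a chiral bis(diarylprolinol)phenol ligand) would enolise the methyl ketone of keto aldehyde A2 and add it to the aldehyde, closing ring A and setting C3 to give A1, the bis-benzyl ether of the target.
- Merits: the stereocentre is made last by a catalyst, C3 needs no protecting group, and the pyranone can be attached to a flat arene early. In these respects it is better than the chosen plan.
- Weak points: A2 is a pentasubstituted benzene whose assembly faces the same placement problem that the furan route solves by connectivity. Its arylacetaldehyde is more acidic than the methyl ketone and enolises toward the arene, so self-condensation competes with the wanted enolate. The product is a zinc aldolate of a β-hydroxy tetralone under basic conditions, which invites retro-aldol erosion and dehydration to a naphthol. The catalyst is established for intermolecular methyl ketone–aldehyde aldols, not for this ring closure.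
- Comparison: the chosen plan is longer, but it sets C3 early with a reagent of known facial sense and never exposes the free aldol to base.

**Alternative 2:** The C3–C4 and C1–C2 bonds are cut. Toluate A4 would be lithiated at its benzylic methyl with lithium diisopropylamide and added to the β-carbon of chiral dioxinone A5 anti to the tert-butyl group; the resulting enolate would then attack the aryl ester to give the dioxanone-fused enol A3.
- Merits: it is the most convergent road. Both ring A bonds form in one operation, the stereocentre comes from a cheap acetal, and the C5 alkyne is present from the start. The chosen plan has to set a late, regioselective iodination (step 11) against this.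
- Weak points: the annulation leaves an extra carboxyl carbon on C2. Removing it requires acetal cleavage and decarboxylation of a β-oxygenated ketone with an acidic C2–H, the conditions under which ring A aromatises. The benzylic lithium may also attack the dioxinone carbonyl directly, A4 needs its own regiocontrolled arene synthesis, and the C8 methyl ether must be cleaved late.
- Comparison: the chosen plan avoids any decarboxylation next to the sensitive carbinol and obtains the phenol free.

**Alternative 3:** The C4–C4a bond is cut. Zerovalent palladium (from Pd(OAc)2 and a chiral ferrocenyl phosphine-oxazoline, with Cs2CO3) would insert into the C4a–Br bond of cyclobutanol A7, cleave one of the two enantiotopic cyclobutane bonds at C1 by β-carbon elimination, and reductively eliminate to form C4–C4a, giving tetralone A6 with C3 set.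
- Merits: it is clearly the shortest way to a complete ring A, and it is catalytic and asymmetric. A7 should come from an aryllithium and a 3-benzyloxycyclobutanone.
- Weak points: after ring opening the alkylpalladium at C4 carries both a hydrogen and a benzyloxy group on C3, so β-elimination can destroy the stereocentre or the oxygen. Selection between the enantiotopic bonds in a 3-alkoxycyclobutanol of this kind is not established. A6 still lacks the C5 substituent, so it needs the same late para-functionalisation as the chosen plan, plus demethylation and debenzylation. The arene of A7 again has to be made regioselectively.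
- Comparison: Alternative 3 reaches a tetralone in fewer steps than phenol 17 is reached here. The chosen plan sets against it a stereocentre from a predictable reagent, no β-oxygenated alkylpalladium, and a ring B whose substitution follows from connectivity.

Key step: step 10

Assumption: all bicyclic compounds keep the tetralone locants C1–C8a of the target, and C1 and the side-chain carbinol carbon are carried as epimer mixtures (both become ketones in step 16), so their SMILES show no descriptor at those centres.

## Route

Step 1
Reactants: 1 4-bromofuran-2-carbaldehyde; 2 1-bromo-3-methylbutane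
Product: 4 4-(3-methylbutyl)furan-2-carbaldehyde, via (3-methylbutyl)zinc bromide 3 (not isolated)
Conditions: 2, Zn dust (activated with TMSCl and 1,2-dibromoethane), LiCl, THF, 50 °C; then 1, Pd(OAc)2 (2 mol %), SPhos (4 mol %), THF, 25 °C
Reagents that add atoms: zinc, [Zn] (kept in 3 only)
Why: Negishi coupling: LiCl-assisted zinc insertion into the primary bromide gives an alkylzinc halide that leaves the aldehyde alone, and a dialkylbiarylphosphine palladium catalyst couples it with the furyl bromide faster than β-hydride elimination.

Step 2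
Reactants: 4 4-(3-methylbutyl)furan-2-carbaldehyde
Product: 5 2-ethenyl-4-(3-methylbutyl)furan
Conditions: Ph3PCH3Br, KOtBu, THF, 0 → 25 °C
Reagents that add atoms: methyltriphenylphosphonium bromide, C[P+](c1ccccc1)(c1ccccc1)c1ccccc1.[Br-]
Why: Wittig methylenation of an aromatic aldehyde; the non-stabilised ylide reacts at 0 °C and the furan ring is untouched.

Step 3
Reactants: 5 2-ethenyl-4-(3-methylbutyl)furan
Product: 7 2-[4-(3-methylbutyl)furan-2-yl]ethan-1-ol, via B-alkyl-9-BBN adduct 6 (not isolated)
Conditions: 9-BBN, THF, 0 → 25 °C; then NaOH, H2O2, 0 °C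
Reagents that add atoms: 9-borabicyclo[3.3.1]nonane, B1C2CCCC1CCC2 (kept in 6 only); hydrogen peroxide, OO
Why: Hydroboration–oxidation: 9-BBN adds to the terminal carbon of the vinyl group only (the furan π bonds are aromatic), and alkaline peroxide converts the C–B bond into the primary alcohol.

Step 4
Reactants: 7 2-[4-(3-methylbutyl)furan-2-yl]ethan-1-ol
Product: 8 2-[4-(3-methylbutyl)furan-2-yl]acetaldehyde
Conditions: Dess–Martin periodinane, NaHCO3, CH2Cl2, 0 °C; filtered, concentrated cold and used at once
Reagents that add atoms: none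
Why: Dess–Martin oxidation under bicarbonate buffer stops at the aldehyde; because a furylacetaldehyde enolises and self-condenses readily, it is not stored or purified.

Step 5
Reactants: 8 2-[4-(3-methylbutyl)furan-2-yl]acetaldehyde
Product: 10 (2S)-1-[4-(3-methylbutyl)furan-2-yl]pent-4-en-2-ol, via diisopinocampheylborinate ester 9 (not isolated)
Conditions: (−)-Ipc2B(allyl) (salt-free, 1 M in pentane), Et2O, −100 → −78 °C; then NaOH, H2O2, 0 → 25 °C
Reagents that add atoms: (−)-B-allyldiisopinocampheylborane, C=CCB([C@@H]1C[C@@H]2C[C@H]([C@H]1C)C2(C)C)[C@@H]1C[C@@H]2C[C@H]([C@H]1C)C2(C)C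
Why: Brown allylboration through a closed chair (Zimmerman–Traxler) transition state; the reagent derived from (+)-α-pinene delivers allyl to the Si face of the aldehyde, which for this substituent pattern gives the (2S) carbinol, the future C3 (R) of the target, and the low temperature and absence of base keep the aldehyde from enolising.

Step 6
Reactants: 10 (2S)-1-[4-(3-methylbutyl)furan-2-yl]pent-4-en-2-ol
Product: 11 tert-butyldimethyl{[(2S)-1-[4-(3-methylbutyl)furan-2-yl]pent-4-en-2-yl]oxy}silane
Conditions: TBSCl, imidazole, DMF, 25 °C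
Reagents that add atoms: tert-butyldimethylsilyl chloride, CC(C)(C)[Si](C)(C)Cl
Why: Silylation of a secondary alcohol; the tert-butyldimethylsilyl ether has to outlast every step up to the last one.

Step 7
Reactants: 11 tert-butyldimethyl{[(2S)-1-[4-(3-methylbutyl)furan-2-yl]pent-4-en-2-yl]oxy}silane
Product: 13 (3R)-3-[(tert-butyldimethylsilyl)oxy]-4-[4-(3-methylbutyl)furan-2-yl]butanal, via vicinal diol 12 (not isolated)
Conditions: OsO4 (2 mol %), NaIO4, 2,6-lutidine, 1,4-dioxane/H2O (3:1), 25 °C
Reagents that add atoms: osmium tetroxide, O=[Os](=O)(=O)=O (catalytic oxygen carrier); sodium periodate, [Na+].[O-]I(=O)(=O)=O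
Why: Lemieux–Johnson cleavage: OsO4 dihydroxylates the monosubstituted alkene in preference to the aromatic furan and periodate cleaves the diol; 2,6-lutidine buffers the medium so that the β-silyloxy aldehyde does not eliminate.

Step 8
Reactants: 13 (3R)-3-[(tert-butyldimethylsilyl)oxy]-4-[4-(3-methylbutyl)furan-2-yl]butanal
Product: 14 (5S)-5-[(tert-butyldimethylsilyl)oxy]-6-[4-(3-methylbutyl)furan-2-yl]-1-(trimethylsilyl)hex-1-yn-3-ol (C3 epimers)
Conditions: Me3SiC≡CH, n-BuLi, THF, −78 °C; then 13, −78 → −20 °C; aq. NH4Cl
Reagents that add atoms: (trimethylsilyl)acetylene, C#C[Si](C)(C)C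
Why: 1,2-Addition of a lithium acetylide to a β-silyloxy aldehyde; both carbinol epimers form and both are used, since this carbon becomes the C1 ketone in step 16, and the silyl cap on the alkyne is the control element of step 10.

Step 9
Reactants: 14 (5S)-5-[(tert-butyldimethylsilyl)oxy]-6-[4-(3-methylbutyl)furan-2-yl]-1-(trimethylsilyl)hex-1-yn-3-ol (C3 epimers)
Product: 15 (5S)-5-[(tert-butyldimethylsilyl)oxy]-6-[4-(3-methylbutyl)furan-2-yl]-3-[(triethylsilyl)oxy]-1-(trimethylsilyl)hex-1-yne (C3 epimers)
Conditions: TESCl, imidazole, DMF, 0 → 25 °C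
Reagents that add atoms: triethylsilyl chloride, CC[Si](Cl)(CC)CC
Why: Silylation; a triethylsilyl ether keeps the propargylic carbon sp3 and unreactive during the gold step and can later be removed beside the tert-butyldimethylsilyl ether.

Step 10
Reactants: 15 (5S)-5-[(tert-butyldimethylsilyl)oxy]-6-[4-(3-methylbutyl)furan-2-yl]-3-[(triethylsilyl)oxy]-1-(trimethylsilyl)hex-1-yne (C3 epimers)
Product: 17 (3R)-3-[(tert-butyldimethylsilyl)oxy]-6-(3-methylbutyl)-1-[(triethylsilyl)oxy]-1,2,3,4-tetrahydronaphthalen-8-ol (C1 epimers), via aryl trimethylsilyl ether 16 (not isolated)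
Conditions: Ph3PAuNTf2 (5 mol %), CH2Cl2 (0.02 M), 25 °C; then K2CO3 (cat.), MeOH, 0 °C
Reagents that add atoms: none
Why: Proposed new method: the closest known reaction type is the gold-catalysed intramolecular furan-yne phenol synthesis of terminal alkynes, extended here to a 1-silylalkyne so that silicon decides where the oxygen ends up. Monovalent gold activates the alkyne and the furan C2–C3 π bond (future C4a–C5) attacks the internal alkyne carbon, which is β to silicon and therefore the more electrophilic one, in 6-exo-dig mode; this closes ring A (C4a–C8a) and gives a cyclopropyl gold carbene that opens to a dienal carbene centred on C8. The aldehyde oxygen adds to the carbene carbon to give an oxepine, whose 6π electrocyclisation to the C7–C8 arene oxide forms C7–C8 and closes ring B. The arene oxide can open by breaking C7–O or C8–O, which amounts to choosing between the σ-complexes of an electrophilic hydroxylation at C8 or at C7; with hydrogen on C8 the alkyl groups on C6 and C4a (ortho and para to C7) would be expected to leave the oxygen on C7, whereas with silicon on C8 the C7–O bond should break because the resulting cation is β to silicon, the ipso σ-complex of an arylsilane. A Brook-type shift of silicon from C8 to the adjacent oxygen then aromatises ring B to the C8 aryl silyl ether 16, which methanolysis converts into phenol 17. No stereocentre is formed: C3 is remote and C1 stays an sp3 silyl ether, which prevents ynone-type polarisation of the alkyne. The step needs chemoselectivity for furan attack over alkyne hydration, protodesilylation of the alkyne and propargylic ionisation; a dry non-nucleophilic medium, a neutral phosphine gold catalyst, high dilution and the electron-rich 2,4-dialkylfuran are meant to secure it.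

Step 11
Reactants: 17 (3R)-3-[(tert-butyldimethylsilyl)oxy]-6-(3-methylbutyl)-1-[(triethylsilyl)oxy]-1,2,3,4-tetrahydronaphthalen-8-ol (C1 epimers)
Product: 18 (3R)-3-[(tert-butyldimethylsilyl)oxy]-5-iodo-6-(3-methylbutyl)-1-[(triethylsilyl)oxy]-1,2,3,4-tetrahydronaphthalen-8-ol (C1 epimers)
Conditions: N-iodosuccinimide, MeCN, −20 → 0 °C, dark
Reagents that add atoms: N-iodosuccinimide, O=C1CCC(=O)N1I
Why: Electrophilic aromatic iodination; the free phenol directs para to C5 (one ortho site is the fusion carbon C8a, and 3,5-dialkylphenols are halogenated at C4), and N-iodosuccinimide without added acid leaves the silyl ethers alone.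

Step 12
Reactants: 19 tert-butyl acetate; 20 3-(trimethylsilyl)prop-2-ynal
Product: 22 tert-butyl 3-hydroxy-5-(trimethylsilyl)pent-4-ynoate (racemic), via lithium enolate 21 (not isolated)
Conditions: LDA, THF, −78 °C; then 20, −78 °C; aq. NH4Cl
Reagents that add atoms: lithium diisopropylamide, [Li+].CC(C)[N-]C(C)C (lithium kept in 21 only)
Why: Aldol addition of an ester lithium enolate to an ynal, which is attacked 1,2 at −78 °C; the carbinol centre is racemic and is removed by oxidation in step 16.

Step 13
Reactants: 22 tert-butyl 3-hydroxy-5-(trimethylsilyl)pent-4-ynoate (racemic)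
Product: 23 tert-butyl 3-hydroxypent-4-ynoate (racemic)
Conditions: K2CO3 (0.2 equiv), MeOH, 0 °C
Reagents that add atoms: none
Why: Methanolysis of the C(sp)–Si bond with catalytic carbonate; the tert-butyl ester does not transesterify under these conditions.

Step 14
Reactants: 18 (3R)-3-[(tert-butyldimethylsilyl)oxy]-5-iodo-6-(3-methylbutyl)-1-[(triethylsilyl)oxy]-1,2,3,4-tetrahydronaphthalen-8-ol (C1 epimers); 23 tert-butyl 3-hydroxypent-4-ynoate (racemic)
Product: 24 tert-butyl 5-{(3R)-3-[(tert-butyldimethylsilyl)oxy]-8-hydroxy-6-(3-methylbutyl)-1-[(triethylsilyl)oxy]-1,2,3,4-tetrahydronaphthalen-5-yl}-3-hydroxypent-4-ynoate (epimers at C1 and at the side-chain carbinol)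
Conditions: Pd(PPh3)2Cl2 (5 mol %), CuI (10 mol %), Et3N/THF (1:1), degassed, 50 °C
Reagents that add atoms: none
Why: Sonogashira coupling of an aryl iodide; the linear alkyne fits between the two ortho substituents, and the phenol and the carbinols need no protection.

Step 15
Reactants: 24 tert-butyl 5-{(3R)-3-[(tert-butyldimethylsilyl)oxy]-8-hydroxy-6-(3-methylbutyl)-1-[(triethylsilyl)oxy]-1,2,3,4-tetrahydronaphthalen-5-yl}-3-hydroxypent-4-ynoate
Product: 25 tert-butyl 5-{(3R)-3-[(tert-butyldimethylsilyl)oxy]-1,8-dihydroxy-6-(3-methylbutyl)-1,2,3,4-tetrahydronaphthalen-5-yl}-3-hydroxypent-4-ynoate (epimers at C1 and at the side-chain carbinol)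
Conditions: HF·pyridine, pyridine, THF, 0 °C
Reagents that add atoms: none
Why: Selective desilylation: under pyridine-buffered HF·pyridine a secondary triethylsilyl ether is cleaved much faster than a secondary tert-butyldimethylsilyl ether, and the buffer avoids ionisation at the ortho-hydroxybenzylic carbon.

Step 16
Reactants: 25 tert-butyl 5-{(3R)-3-[(tert-butyldimethylsilyl)oxy]-1,8-dihydroxy-6-(3-methylbutyl)-1,2,3,4-tetrahydronaphthalen-5-yl}-3-hydroxypent-4-ynoate
Product: 26 tert-butyl 5-{(3R)-3-[(tert-butyldimethylsilyl)oxy]-8-hydroxy-6-(3-methylbutyl)-1-oxo-1,2,3,4-tetrahydronaphthalen-5-yl}-3-oxopent-4-ynoate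
Conditions: MnO2 (activated, excess), CH2Cl2, 25 °C
Reagents that add atoms: none
Why: MnO2 oxidises benzylic and propargylic alcohols and leaves phenols and silyl ethers alone; both epimeric carbinols become ketones, so the diastereomer mixture converges to a single compound.

Step 17
Reactants: 26 tert-butyl 5-{(3R)-3-[(tert-butyldimethylsilyl)oxy]-8-hydroxy-6-(3-methylbutyl)-1-oxo-1,2,3,4-tetrahydronaphthalen-5-yl}-3-oxopent-4-ynoate
Product: 27 (3R)-3-[(tert-butyldimethylsilyl)oxy]-8-hydroxy-5-(4-hydroxy-2-oxo-2H-pyran-6-yl)-6-(3-methylbutyl)-3,4-dihydronaphthalen-1(2H)-one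
Conditions: Ph3PAuNTf2 (5 mol %), MeNO2/AcOH (4:1), 25 °C
Reagents that add atoms: none
Why: Gold-catalysed cyclisation of a tert-butyl 3-oxoalk-4-ynoate to a 4-hydroxy-2-pyranone: the ester carbonyl oxygen attacks the gold-activated alkyne at the aryl-bearing carbon (6-endo-dig), the tert-butyl group leaves as isobutene, and protodeauration with tautomerisation gives the pyranone; the C3 silyl ether keeps that oxygen from adding to the ynone.

Step 18
Reactants: 27 (3R)-3-[(tert-butyldimethylsilyl)oxy]-8-hydroxy-5-(4-hydroxy-2-oxo-2H-pyran-6-yl)-6-(3-methylbutyl)-3,4-dihydronaphthalen-1(2H)-one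
Product: 28 (3R)-3,8-dihydroxy-5-(4-hydroxy-2-oxo-2H-pyran-6-yl)-6-(3-methylbutyl)-3,4-dihydronaphthalen-1(2H)-one
Conditions: HF (48% aq.), MeCN, 0 → 25 °C
Reagents that add atoms: none
Why: Fluoride-assisted acidic desilylation; aqueous HF in MeCN frees the C3 carbinol without the base or strong acid that would dehydrate the β-hydroxy ketone to a naphthol.

## Compound list

1 | 4-bromofuran-2-carbaldehyde | O=Cc1cc(Br)co1 | starting material
2 | 1-bromo-3-methylbutane | CC(C)CCBr | starting material
3 | (3-methylbutyl)zinc bromide | CC(C)CC[Zn]Br | intermediate (not isolated)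
4 | 4-(3-methylbutyl)furan-2-carbaldehyde | CC(C)CCc1coc(C=O)c1 | intermediate
5 | 2-ethenyl-4-(3-methylbutyl)furan | CC(C)CCc1coc(C=C)c1 | intermediate
6 | 9-{2-[4-(3-methylbutyl)furan-2-yl]ethyl}-9-borabicyclo[3.3.1]nonane | CC(C)CCc1coc(CCB2C3CCCC2CCC3)c1 | intermediate (not isolated)
7 | 2-[4-(3-methylbutyl)furan-2-yl]ethan-1-ol | CC(C)CCc1coc(CCO)c1 | intermediate
8 | 2-[4-(3-methylbutyl)furan-2-yl]acetaldehyde | CC(C)CCc1coc(CC=O)c1 | intermediate
9 | (2S)-1-[4-(3-methylbutyl)furan-2-yl]pent-4-en-2-yl diisopinocampheylborinate | CC(C)CCc1coc(C[C@@H](OB([C@@H]2C[C@@H]3C[C@H]([C@H]2C)C3(C)C)[C@@H]2C[C@@H]3C[C@H]([C@H]2C)C3(C)C)CC=C)c1 | intermediate (not isolated)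
10 | (2S)-1-[4-(3-methylbutyl)furan-2-yl]pent-4-en-2-ol | CC(C)CCc1coc(C[C@@H](O)CC=C)c1 | intermediate
11 | tert-butyldimethyl{[(2S)-1-[4-(3-methylbutyl)furan-2-yl]pent-4-en-2-yl]oxy}silane | CC(C)CCc1coc(C[C@@H](O[Si](C)(C)C(C)(C)C)CC=C)c1 | intermediate
12 | (4S)-4-[(tert-butyldimethylsilyl)oxy]-5-[4-(3-methylbutyl)furan-2-yl]pentane-1,2-diol (C2 epimers) | CC(C)CCc1coc(C[C@@H](O[Si](C)(C)C(C)(C)C)CC(O)CO)c1 | intermediate (not isolated)
13 | (3R)-3-[(tert-butyldimethylsilyl)oxy]-4-[4-(3-methylbutyl)furan-2-yl]butanal | CC(C)CCc1coc(C[C@@H](O[Si](C)(C)C(C)(C)C)CC=O)c1 | intermediate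
14 | (5S)-5-[(tert-butyldimethylsilyl)oxy]-6-[4-(3-methylbutyl)furan-2-yl]-1-(trimethylsilyl)hex-1-yn-3-ol (C3 epimers) | CC(C)CCc1coc(C[C@@H](O[Si](C)(C)C(C)(C)C)CC(O)C#C[Si](C)(C)C)c1 | intermediate
15 | (5S)-5-[(tert-butyldimethylsilyl)oxy]-6-[4-(3-methylbutyl)furan-2-yl]-3-[(triethylsilyl)oxy]-1-(trimethylsilyl)hex-1-yne (C3 epimers) | CC(C)CCc1coc(C[C@@H](O[Si](C)(C)C(C)(C)C)CC(C#C[Si](C)(C)C)O[Si](CC)(CC)CC)c1 | intermediate (key-step precursor)
16 | (3R)-3-[(tert-butyldimethylsilyl)oxy]-6-(3-methylbutyl)-1-[(triethylsilyl)oxy]-8-[(trimethylsilyl)oxy]-1,2,3,4-tetrahydronaphthalene (C1 epimers) | CC(C)CCc1cc(O[Si](C)(C)C)c2c(c1)C[C@@H](O[Si](C)(C)C(C)(C)C)CC2O[Si](CC)(CC)CC | intermediate (not isolated)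
17 | (3R)-3-[(tert-butyldimethylsilyl)oxy]-6-(3-methylbutyl)-1-[(triethylsilyl)oxy]-1,2,3,4-tetrahydronaphthalen-8-ol (C1 epimers) | CC(C)CCc1cc(O)c2c(c1)C[C@@H](O[Si](C)(C)C(C)(C)C)CC2O[Si](CC)(CC)CC | intermediate (key-step product)
18 | (3R)-3-[(tert-butyldimethylsilyl)oxy]-5-iodo-6-(3-methylbutyl)-1-[(triethylsilyl)oxy]-1,2,3,4-tetrahydronaphthalen-8-ol (C1 epimers) | CC(C)CCc1cc(O)c2c(c1I)C[C@@H](O[Si](C)(C)C(C)(C)C)CC2O[Si](CC)(CC)CC | intermediate
19 | tert-butyl acetate | CC(=O)OC(C)(C)C | starting material
20 | 3-(trimethylsilyl)prop-2-ynal | O=CC#C[Si](C)(C)C | starting material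
21 | lithium enolate of tert-butyl acetate | C=C(O[Li])OC(C)(C)C | intermediate (not isolated)
22 | tert-butyl 3-hydroxy-5-(trimethylsilyl)pent-4-ynoate (racemic) | C[Si](C)(C)C#CC(O)CC(=O)OC(C)(C)C | intermediate
23 | tert-butyl 3-hydroxypent-4-ynoate (racemic) | C#CC(O)CC(=O)OC(C)(C)C | intermediate
24 | tert-butyl 5-{(3R)-3-[(tert-butyldimethylsilyl)oxy]-8-hydroxy-6-(3-methylbutyl)-1-[(triethylsilyl)oxy]-1,2,3,4-tetrahydronaphthalen-5-yl}-3-hydroxypent-4-ynoate (epimer mixture) | CC(C)CCc1cc(O)c2c(c1C#CC(O)CC(=O)OC(C)(C)C)C[C@@H](O[Si](C)(C)C(C)(C)C)CC2O[Si](CC)(CC)CC | intermediate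
25 | tert-butyl 5-{(3R)-3-[(tert-butyldimethylsilyl)oxy]-1,8-dihydroxy-6-(3-methylbutyl)-1,2,3,4-tetrahydronaphthalen-5-yl}-3-hydroxypent-4-ynoate (epimer mixture) | CC(C)CCc1cc(O)c2c(c1C#CC(O)CC(=O)OC(C)(C)C)C[C@@H](O[Si](C)(C)C(C)(C)C)CC2O | intermediate
26 | tert-butyl 5-{(3R)-3-[(tert-butyldimethylsilyl)oxy]-8-hydroxy-6-(3-methylbutyl)-1-oxo-1,2,3,4-tetrahydronaphthalen-5-yl}-3-oxopent-4-ynoate | CC(C)CCc1cc(O)c2c(c1C#CC(=O)CC(=O)OC(C)(C)C)C[C@@H](O[Si](C)(C)C(C)(C)C)CC2=O | intermediate
27 | (3R)-3-[(tert-butyldimethylsilyl)oxy]-8-hydroxy-5-(4-hydroxy-2-oxo-2H-pyran-6-yl)-6-(3-methylbutyl)-3,4-dihydronaphthalen-1(2H)-one | CC(C)CCc1cc(O)c2c(c1-c1cc(O)cc(=O)o1)C[C@@H](O[Si](C)(C)C(C)(C)C)CC2=O | intermediate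
28 | (3R)-3,8-dihydroxy-5-(4-hydroxy-2-oxo-2H-pyran-6-yl)-6-(3-methylbutyl)-3,4-dihydronaphthalen-1(2H)-one | CC(C)CCc1cc(O)c2c(c1-c1cc(O)cc(=O)o1)C[C@@H](O)CC2=O | target

## Step count and least certain steps

Total step count: 18 (16 in the main line, 2 for alkyne 23). Longest linear sequence: 16 steps (steps 1–11 and 14–18).

**Step 10 (key step, proposed new method).**
- Risk: the silyl-capped alkyne may cyclise too slowly. A six-membered exo closure of an unbranched carbon tether onto a hindered alkyne gives protodesilylation of the alkyne, loss of the propargylic silyl ether or alkyne hydration time to compete, so that the silicon-directed opening never comes into play.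
- Fallback (known chemistry; sets out from 15, returns at 17): the alkyne silyl group is removed with K2CO3 in MeOH (25 °C) to give the terminal alkyne (5S)-5-[(tert-butyldimethylsilyl)oxy]-6-[4-(3-methylbutyl)furan-2-yl]-3-[(triethylsilyl)oxy]hex-1-yne F1. This is the standard substrate type of the gold phenol synthesis and would be cycloisomerised with AuCl3 (5 mol %) in MeCN or with the same phosphine gold catalyst. Ring formation then rests on documented reactivity, but the position of the oxygen is no longer enforced. Phenol 17 would have to be separated from material oxygenated at C7, and the catalyst and solvent would be screened for the better ratio.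

**Step 4 (with step 5).**
- Risk: self-condensation and enolisation of the furylacetaldehyde between oxidation and allylboration, lowering the yield and the enantiomeric purity of 10.
- Fallback (sets out from 7, returns at 10): Krische allylation at the alcohol oxidation level with [Ir(cod)Cl]2, (S)-BINAP, 4-chloro-3-nitrobenzoic acid, Cs2CO3 and allyl acetate in THF at 100 °C. The aldehyde then exists only transiently on iridium and is never handled. This fallback makes no new compound (F0). The facial sense of the (S)-ligand is assigned by analogy with unbranched primary alcohols and would be confirmed by Mosher ester analysis of 10 before scale-up.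

**Step 11.**
- Risk: iodination at C7, or at both C5 and C7, because the phenol with a benzylic ether beside it is very electron-rich.
- Fallback (sets out from 17, returns at 26; one step longer): C1 is oxidised before the halogen is introduced.
  - HF·pyridine/pyridine removes the triethylsilyl group to give (3R)-3-[(tert-butyldimethylsilyl)oxy]-6-(3-methylbutyl)-1,2,3,4-tetrahydronaphthalene-1,8-diol F2.
  - MnO2 gives (3R)-3-[(tert-butyldimethylsilyl)oxy]-8-hydroxy-6-(3-methylbutyl)-3,4-dihydronaphthalen-1(2H)-one F3. Here the phenol is hydrogen-bonded to the ketone and ring B is deactivated, so iodination should be slower and stop cleanly after one substitution para to the hydroxyl, as for salicyl ketones.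
  - N-Iodosuccinimide gives the 5-iodo tetralone F4.
  - Sonogashira coupling with 23 gives tert-butyl 5-{(3R)-3-[(tert-butyldimethylsilyl)oxy]-8-hydroxy-6-(3-methylbutyl)-1-oxo-1,2,3,4-tetrahydronaphthalen-5-yl}-3-hydroxypent-4-ynoate F5.
  - MnO2 oxidation of the propargylic alcohol gives 26.

**Step 17.**
- Risk: attack of the ester oxygen at an alkyne carbon flanked by a di-ortho-substituted aryl group may be slow, so that hydration of the ynone, or loss of the C3 silyl group followed by addition of the C3 hydroxyl to the ynone, takes over.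
- Fallback (sets out from 26, returns at 27): the pyranone is closed as a classical triketide.
  - Conjugate addition of pyrrolidine to the ynone gives the enaminone tert-butyl (4E)-5-aryl-3-oxo-5-(pyrrolidin-1-yl)pent-4-enoate F6.
  - Hydrolysis with aqueous acetic acid gives the 3,5-diketo ester tert-butyl 5-aryl-3,5-dioxopentanoate F7.
  - Heating in toluene (110 °C) expels tert-butanol to form an acylketene, which lactonises through the aryl ketone enol to 27.

## Further compounds

F1 | step 10 | (5S)-5-[(tert-butyldimethylsilyl)oxy]-6-[4-(3-methylbutyl)furan-2-yl]-3-[(triethylsilyl)oxy]hex-1-yne (C3 epimers) | CC(C)CCc1coc(C[C@@H](O[Si](C)(C)C(C)(C)C)CC(C#C)O[Si](CC)(CC)CC)c1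
F0 | step 4 | none | none
F2 | step 11 | (3R)-3-[(tert-butyldimethylsilyl)oxy]-6-(3-methylbutyl)-1,2,3,4-tetrahydronaphthalene-1,8-diol (C1 epimers) | CC(C)CCc1cc(O)c2c(c1)C[C@@H](O[Si](C)(C)C(C)(C)C)CC2O
F3 | step 11 | (3R)-3-[(tert-butyldimethylsilyl)oxy]-8-hydroxy-6-(3-methylbutyl)-3,4-dihydronaphthalen-1(2H)-one | CC(C)CCc1cc(O)c2c(c1)C[C@@H](O[Si](C)(C)C(C)(C)C)CC2=O
F4 | step 11 | (3R)-3-[(tert-butyldimethylsilyl)oxy]-8-hydroxy-5-iodo-6-(3-methylbutyl)-3,4-dihydronaphthalen-1(2H)-one | CC(C)CCc1cc(O)c2c(c1I)C[C@@H](O[Si](C)(C)C(C)(C)C)CC2=O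
F5 | step 11 | tert-butyl 5-{(3R)-3-[(tert-butyldimethylsilyl)oxy]-8-hydroxy-6-(3-methylbutyl)-1-oxo-1,2,3,4-tetrahydronaphthalen-5-yl}-3-hydroxypent-4-ynoate (carbinol epimers) | CC(C)CCc1cc(O)c2c(c1C#CC(O)CC(=O)OC(C)(C)C)C[C@@H](O[Si](C)(C)C(C)(C)C)CC2=O
F6 | step 17 | tert-butyl (4E)-5-{(3R)-3-[(tert-butyldimethylsilyl)oxy]-8-hydroxy-6-(3-methylbutyl)-1-oxo-1,2,3,4-tetrahydronaphthalen-5-yl}-3-oxo-5-(pyrrolidin-1-yl)pent-4-enoate | CC(C)CCc1cc(O)c2c(c1/C(=C\C(=O)CC(=O)OC(C)(C)C)N1CCCC1)C[C@@H](O[Si](C)(C)C(C)(C)C)CC2=O
F7 | step 17 | tert-butyl 5-{(3R)-3-[(tert-butyldimethylsilyl)oxy]-8-hydroxy-6-(3-methylbutyl)-1-oxo-1,2,3,4-tetrahydronaphthalen-5-yl}-3,5-dioxopentanoate | CC(C)CCc1cc(O)c2c(c1C(=O)CC(=O)CC(=O)OC(C)(C)C)C[C@@H](O[Si](C)(C)C(C)(C)C)CC2=O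
A1 | alternative 1 | (3R)-8-(benzyloxy)-5-[4-(benzyloxy)-2-oxo-2H-pyran-6-yl]-3-hydroxy-6-(3-methylbutyl)-3,4-dihydronaphthalen-1(2H)-one | CC(C)CCc1cc(OCc2ccccc2)c2c(c1-c1cc(OCc3ccccc3)cc(=O)o1)C[C@@H](O)CC2=O
A2 | alternative 1 | 2-{2-acetyl-3-(benzyloxy)-6-[4-(benzyloxy)-2-oxo-2H-pyran-6-yl]-5-(3-methylbutyl)phenyl}acetaldehyde | CC(C)CCc1cc(OCc2ccccc2)c(C(C)=O)c(CC=O)c1-c1cc(OCc2ccccc2)cc(=O)o1
A3 | alternative 2 | C1 enol of the 2-tert-butyl-1,3-dioxan-4-one-fused 8-methoxy-6-(3-methylbutyl)-5-[(triisopropylsilyl)ethynyl]tetralone | CC(C)CCc1cc(OC)c2c(c1C#C[Si](C(C)C)(C(C)C)C(C)C)C[C@H]1O[C@H](C(C)(C)C)OC(=O)C1=C2O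
A4 | alternative 2 | methyl 2-methoxy-6-methyl-4-(3-methylbutyl)-5-[(triisopropylsilyl)ethynyl]benzoate | COC(=O)c1c(OC)cc(CCC(C)C)c(C#C[Si](C(C)C)(C(C)C)C(C)C)c1C
A5 | alternative 2 | (2S)-2-tert-butyl-4H-1,3-dioxin-4-one | O=C1C=CO[C@H](C(C)(C)C)O1
A6 | alternative 3 | (3R)-3-(benzyloxy)-8-methoxy-6-(3-methylbutyl)-3,4-dihydronaphthalen-1(2H)-one | CC(C)CCc1cc(OC)c2c(c1)C[C@@H](OCc1ccccc1)CC2=O
A7 | alternative 3 | cis-3-(benzyloxy)-1-[2-bromo-6-methoxy-4-(3-methylbutyl)phenyl]cyclobutan-1-ol (hydroxyl cis to benzyloxy) | CC(C)CCc1cc(Br)c([C@]2(O)C[C@@H](OCc3ccccc3)C2)c(OC)c1
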